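Everything rests on opening the cyclopentane ring of the trans-hydrindane at C2–C3 and C1–C7a (octahydroindene numbering). The key step exploits that C7a is a methyl-bearing quaternary ring-fusion carbon next to C3a: C3, C3a, C7a and the gem-dimethyl six-membered ring are the skeleton of β-cyclocitral, and C1–C2 is a two-carbon (E)-alkenyllithium. In one flask the alkenyllithium adds to the aldehyde and the doubly allylic divinyl carbinol so formed is ionised; 4π-conrotatory electrocyclisation of the pentadienyl cation forges C7a and delivers a cyclopentadiene. Hydrogenation anti to the angular methyl then sets the trans fusion; the lactone side chain follows by auxiliary-controlled conjugate addition and aldol reactions.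

Key step: step 3

Assumption (chemistry): the conrotation in step 3 is taken to form the new bond anti to the silyloxy group of the A(1,3)-minimised cation, which makes (S)-but-3-yn-2-ol the matched precursor; if the sense is the opposite, (R)-but-3-yn-2-ol is used instead, with no change downstream because this carbinol centre is destroyed in step 6.

Step 1
Reactants: 1 (S)-but-3-yn-2-ol
Product: 2 (S)-(but-3-yn-2-yloxy)tri(propan-2-yl)silane
Conditions: TIPSOTf, 2,6-lutidine, CH2Cl2, 0 °C to rt
Reagents that add atoms: triisopropylsilyl trifluoromethanesulfonate, CC(C)[Si](OS(=O)(=O)C(F)(F)F)(C(C)C)C(C)C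
Why: Silyl ether protection of the secondary propargylic alcohol with a silyl triflate and a hindered pyridine base leaves the stereocentre untouched, and the bulky TIPS group is chosen to survive t-BuLi, acid and hydrogenation.

Step 2
Reactants: 2 (S)-(but-3-yn-2-yloxy)tri(propan-2-yl)silane
Product: 4 (S,E)-[(4-iodobut-3-en-2-yl)oxy]tri(propan-2-yl)silane, via alkenylzirconocene 3 (not isolated)
Conditions: Cp2Zr(H)Cl, THF, rt; then I2, 0 °C
Reagents that add atoms: iodine, II
Why: Schwartz hydrozirconation of the terminal alkyne is syn and places zirconium on the terminal carbon, and iodinolysis with retention should give the (E)-alkenyl iodide.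

Step 3
Reactants: 4 (S,E)-[(4-iodobut-3-en-2-yl)oxy]tri(propan-2-yl)silane; 5 β-cyclocitral
Product: 8 {(1S)-1-[(7aS)-4,4,7a-trimethyl-5,6,7,7a-tetrahydro-4H-inden-1-yl]ethoxy}tri(propan-2-yl)silane, via alkenyllithium 6 (not isolated), via divinyl carbinol 7 (not isolated)
Conditions: t-BuLi (2.1 equiv), Et2O, −78 °C; 5, −78 to 0 °C; then TsOH·H2O (1.2 equiv), Et2O, −20 to 0 °C
Reagents that add atoms: none
Why: Iodine–lithium exchange gives the (E)-alkenyllithium 6, whose 1,2-addition to the hindered enal 5 forms the C2–C3 bond and the doubly allylic alkoxide of 7; acid then ionises this carbinol to a pentadienyl cation spanning the ring alkene and the side-chain alkene, which undergoes thermal 4π-conrotatory electrocyclisation to forge the C1–C7a bond and, after loss of the C1 proton, gives the cyclopentadiene 8. The closest known reactions are the dehydrative Nazarov-type cyclisation of divinyl carbinols to cyclopentadienes (the alkenyllithium/acid route to pentamethylcyclopentadiene) and the Nazarov cyclisation itself. The five-membered ring is closed by a 4π-electrocyclic ring closure of the cation, not by nucleophilic or radical attack, so the usual preference against 5-endo closure does not apply. The only new stereocentre is quaternary C7a; its configuration is decided by the sense of conrotation, which is biased by the silyloxy-bearing stereocentre on the cation terminus, and it cannot be lost afterwards because C7a carries no hydrogen and the 5,5-disubstituted cyclopentadiene cannot shift its double bonds. The step needs ionisation at the bis-allylic carbinol in preference to the allylic silyl ether (secured by double allylic stabilisation and the poor leaving-group ability of the silyloxy group) and ring closure in preference to elimination (secured because triene formation is reversible under acid whereas electrocyclisation is not).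

Step 4
Reactants: 8 {(1S)-1-[(7aS)-4,4,7a-trimethyl-5,6,7,7a-tetrahydro-4H-inden-1-yl]ethoxy}tri(propan-2-yl)silane
Product: 9 {(1S)-1-[(1S,3aS,7aS)-4,4,7a-trimethyloctahydro-1H-inden-1-yl]ethoxy}tri(propan-2-yl)silane
Conditions: H2 (30 bar), 5% Rh/Al2O3, EtOAc, rt
Reagents that add atoms: none
Why: Heterogeneous hydrogenation should add hydrogen to both ring alkenes from the face opposite the angular C7a methyl (as in the hydrogenation of 16-ene-20-oxo and 14-ene steroids), setting C1–H and C3a–H anti to the methyl, i.e. the trans ring fusion with the C1 substituent cis to the methyl, while rhodium avoids allylic C–O hydrogenolysis.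

Step 5
Reactants: 9 {(1S)-1-[(1S,3aS,7aS)-4,4,7a-trimethyloctahydro-1H-inden-1-yl]ethoxy}tri(propan-2-yl)silane
Product: 10 (1S)-1-[(1S,3aS,7aS)-4,4,7a-trimethyloctahydro-1H-inden-1-yl]ethan-1-ol
Conditions: TBAF, THF, 50 °C
Reagents that add atoms: none
Why: Fluoride-mediated silyl ether cleavage touches no stereocentre, and the free alcohol is the stage at which the diastereomer from the minor sense of conrotation in step 3 can be removed by chromatography.

Step 6
Reactants: 10 (1S)-1-[(1S,3aS,7aS)-4,4,7a-trimethyloctahydro-1H-inden-1-yl]ethan-1-ol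
Product: 11 1-[(1S,3aS,7aS)-4,4,7a-trimethyloctahydro-1H-inden-1-yl]ethan-1-one
Conditions: Dess–Martin periodinane, NaHCO3, CH2Cl2, rt
Reagents that add atoms: none
Why: Dess–Martin oxidation of the secondary alcohol gives the methyl ketone under neutral conditions, and the acetyl group at C1 already sits in the thermodynamically preferred orientation cis to the angular methyl (as in 17β-acetyl steroids), so epimerisation is not a threat.

Step 7
Reactants: 11 1-[(1S,3aS,7aS)-4,4,7a-trimethyloctahydro-1H-inden-1-yl]ethan-1-one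
Product: 12 N'-{(1E)-1-[(1S,3aS,7aS)-4,4,7a-trimethyloctahydro-1H-inden-1-yl]ethylidene}-2,4,6-tri(propan-2-yl)benzenesulfonohydrazide
Conditions: 2,4,6-triisopropylbenzenesulfonyl hydrazide, cat. HCl, THF, rt
Reagents that add atoms: 2,4,6-triisopropylbenzenesulfonyl hydrazide, NNS(=O)(=O)c1c(C(C)C)cc(C(C)C)cc1C(C)C
Why: Condensation of the ketone with the arylsulfonyl hydrazide gives the trisylhydrazone required for a Shapiro reaction, with the N–N bond anti to the bulky hydrindanyl group.

Step 8
Reactants: 13 (diethoxyphosphoryl)acetic acid; 14 (S)-4-benzyl-1,3-oxazolidin-2-one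
Product: 16 diethyl {2-[(4S)-4-benzyl-2-oxo-1,3-oxazolidin-3-yl]-2-oxoethyl}phosphonate, via mixed anhydride 15 (not isolated)
Conditions: PivCl, Et3N, THF, −20 °C; then 14, LiCl, rt
Reagents that add atoms: none
Why: N-Acylation of the oxazolidinone through the mixed pivalic anhydride under LiCl/Et3N conditions is a standard route to Evans imides and leaves the auxiliary stereocentre untouched.

Step 9
Reactants: 16 diethyl {2-[(4S)-4-benzyl-2-oxo-1,3-oxazolidin-3-yl]-2-oxoethyl}phosphonate; 17 (tert-butyldimethylsilyloxy)acetaldehyde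
Product: 18 (4S)-4-benzyl-3-[(2E)-4-(tert-butyldimethylsilyloxy)but-2-enoyl]-1,3-oxazolidin-2-one
Conditions: LiCl, i-Pr2NEt, MeCN, rt
Reagents that add atoms: none
Why: Horner–Wadsworth–Emmons olefination under Masamune–Roush conditions should give the (E)-enoyl imide from the stabilised phosphonate and the unhindered aldehyde.

Step 10
Reactants: 12 N'-{(1E)-1-[(1S,3aS,7aS)-4,4,7a-trimethyloctahydro-1H-inden-1-yl]ethylidene}-2,4,6-tri(propan-2-yl)benzenesulfonohydrazide; 18 (4S)-4-benzyl-3-[(2E)-4-(tert-butyldimethylsilyloxy)but-2-enoyl]-1,3-oxazolidin-2-one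
Product: 21 (4S)-4-benzyl-3-{(3R)-3-[(tert-butyldimethylsilyloxy)methyl]-4-[(1R,3aS,7aS)-4,4,7a-trimethyloctahydro-1H-inden-1-yl]pent-4-enoyl}-1,3-oxazolidin-2-one, via alkenyllithium 19 (not isolated), via alkenylcopper 20 (not isolated)
Conditions: n-BuLi (2.2 equiv), THF, −78 to 0 °C; CuBr·SMe2, MgBr2·OEt2, THF/Me2S, −40 °C; 18, −40 to −15 °C; NH4Cl (aq)
Reagents that add atoms: none
Why: The Shapiro reaction (deprotonation at the methyl group syn to the sulfonamide, loss of sulfinate and N2) gives the 1,1-disubstituted alkenyllithium, whose copper derivative adds 1,4 to the magnesium-chelated s-cis enoyl imide from the face opposite the benzyl group (auxiliary-controlled organocopper conjugate addition), setting the (R) centre that will carry the acetoxymethyl group and installing the 1,1-disubstituted alkene.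

Step 11
Reactants: 21 (4S)-4-benzyl-3-{(3R)-3-[(tert-butyldimethylsilyloxy)methyl]-4-[(1R,3aS,7aS)-4,4,7a-trimethyloctahydro-1H-inden-1-yl]pent-4-enoyl}-1,3-oxazolidin-2-one; 22 ethyl glyoxylate
Product: 24 ethyl (2S,3S,4R)-3-{[(4S)-4-benzyl-2-oxo-1,3-oxazolidin-3-yl]carbonyl}-4-[(tert-butyldimethylsilyloxy)methyl]-2-hydroxy-5-[(1R,3aS,7aS)-4,4,7a-trimethyloctahydro-1H-inden-1-yl]hex-5-enoate, via boron enolate 23 (not isolated)
Conditions: Bu2BOTf, i-Pr2NEt, CH2Cl2, −78 to 0 °C; 22, −78 to −20 °C; pH 7 buffer, MeOH, H2O2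
Reagents that add atoms: none
Why: The Evans syn-aldol reaction of the (Z)-boron enolate with the glyoxylate through a Zimmerman–Traxler chair, with the benzyl group of the auxiliary dictating the enolate face, should set the two adjacent centres (future lactone C3 and the hydroxyl-bearing C4) in the syn relationship that becomes trans on the lactone ring.

Step 12
Reactants: 24 ethyl (2S,3S,4R)-3-{[(4S)-4-benzyl-2-oxo-1,3-oxazolidin-3-yl]carbonyl}-4-[(tert-butyldimethylsilyloxy)methyl]-2-hydroxy-5-[(1R,3aS,7aS)-4,4,7a-trimethyloctahydro-1H-inden-1-yl]hex-5-enoate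
Product: 26 (3S,4R)-3-hydroxy-4-{(2R)-1-hydroxy-3-[(1R,3aS,7aS)-4,4,7a-trimethyloctahydro-1H-inden-1-yl]but-3-en-2-yl}oxolan-2-one, via diol ester 25 (not isolated)
Conditions: LiBH4, MeOH (1 equiv), THF, −10 °C; then PPTS, MeOH, 40 °C
Reagents that add atoms: none
Why: LiBH4 should reduce the imide carbonyl in preference to the ester (reductive removal of the Evans auxiliary), and under mild acid the new primary alcohol lactonises onto the ethyl ester (γ-lactone favoured over the δ-lactone) while the primary silyl ether is cleaved by methanolysis, all without touching a stereocentre or protonating the alkene.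

Step 13
Reactants: 26 (3S,4R)-3-hydroxy-4-{(2R)-1-hydroxy-3-[(1R,3aS,7aS)-4,4,7a-trimethyloctahydro-1H-inden-1-yl]but-3-en-2-yl}oxolan-2-one
Product: 27 (2R)-2-[(3R,4S)-4-hydroxy-5-oxooxolan-3-yl]-3-[(1R,3aS,7aS)-4,4,7a-trimethyloctahydro-1H-inden-1-yl]but-3-en-1-yl acetate
Conditions: AcCl, 2,4,6-collidine, CH2Cl2, −78 °C
Reagents that add atoms: acetyl chloride, CC(=O)Cl
Why: Selective O-acylation with an acyl chloride and collidine at low temperature should acetylate the primary alcohol and leave the more hindered, less nucleophilic secondary hydroxyl next to the lactone carbonyl free.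

Compound list

1 | (S)-but-3-yn-2-ol | C[C@H](O)C#C | starting material
2 | (S)-(but-3-yn-2-yloxy)tri(propan-2-yl)silane | C[C@H](O[Si](C(C)C)(C(C)C)C(C)C)C#C | intermediate
3 | chlorobis(cyclopentadienyl)[(1E,3S)-3-(triisopropylsilyloxy)but-1-en-1-yl]zirconium | C[C@H](O[Si](C(C)C)(C(C)C)C(C)C)/C=C/[Zr](Cl)(C1C=CC=C1)C1C=CC=C1 | intermediate (not isolated)
4 | (S,E)-[(4-iodobut-3-en-2-yl)oxy]tri(propan-2-yl)silane | C[C@H](O[Si](C(C)C)(C(C)C)C(C)C)/C=C/I | intermediate
5 | β-cyclocitral (2,6,6-trimethylcyclohex-1-ene-1-carbaldehyde) | CC1=C(C=O)C(C)(C)CCC1 | starting material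
6 | [(1E,3S)-3-(triisopropylsilyloxy)but-1-en-1-yl]lithium | C[C@H](O[Si](C(C)C)(C(C)C)C(C)C)/C=C/[Li] | intermediate (not isolated)
7 | (2E,4S)-1-(2,6,6-trimethylcyclohex-1-en-1-yl)-4-(triisopropylsilyloxy)pent-2-en-1-ol (both C1 epimers, formed as the lithium alkoxide) | C[C@H](O[Si](C(C)C)(C(C)C)C(C)C)/C=C/C(O)C1=C(C)CCCC1(C)C | intermediate (not isolated)
8 | {(1S)-1-[(7aS)-4,4,7a-trimethyl-5,6,7,7a-tetrahydro-4H-inden-1-yl]ethoxy}tri(propan-2-yl)silane | C[C@H](O[Si](C(C)C)(C(C)C)C(C)C)C1=CC=C2C(C)(C)CCC[C@]12C | intermediate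
9 | {(1S)-1-[(1S,3aS,7aS)-4,4,7a-trimethyloctahydro-1H-inden-1-yl]ethoxy}tri(propan-2-yl)silane | C[C@H](O[Si](C(C)C)(C(C)C)C(C)C)[C@H]1CC[C@H]2C(C)(C)CCC[C@]12C | intermediate
10 | (1S)-1-[(1S,3aS,7aS)-4,4,7a-trimethyloctahydro-1H-inden-1-yl]ethan-1-ol | C[C@H](O)[C@H]1CC[C@H]2C(C)(C)CCC[C@]12C | intermediate
11 | 1-[(1S,3aS,7aS)-4,4,7a-trimethyloctahydro-1H-inden-1-yl]ethan-1-one | CC(=O)[C@H]1CC[C@H]2C(C)(C)CCC[C@]12C | intermediate
12 | N'-{(1E)-1-[(1S,3aS,7aS)-4,4,7a-trimethyloctahydro-1H-inden-1-yl]ethylidene}-2,4,6-tri(propan-2-yl)benzenesulfonohydrazide | C/C(=N\NS(=O)(=O)c1c(C(C)C)cc(C(C)C)cc1C(C)C)[C@H]1CC[C@H]2C(C)(C)CCC[C@]12C | intermediate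
13 | (diethoxyphosphoryl)acetic acid | CCOP(=O)(OCC)CC(=O)O | starting material
14 | (S)-4-benzyl-1,3-oxazolidin-2-one | O=C1N[C@@H](Cc2ccccc2)CO1 | starting material
15 | (diethoxyphosphoryl)acetic pivalic anhydride | CCOP(=O)(OCC)CC(=O)OC(=O)C(C)(C)C | intermediate (not isolated)
16 | diethyl {2-[(4S)-4-benzyl-2-oxo-1,3-oxazolidin-3-yl]-2-oxoethyl}phosphonate | CCOP(=O)(OCC)CC(=O)N1[C@@H](Cc2ccccc2)COC1=O | intermediate
17 | (tert-butyldimethylsilyloxy)acetaldehyde | CC(C)(C)[Si](C)(C)OCC=O | starting material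
18 | (4S)-4-benzyl-3-[(2E)-4-(tert-butyldimethylsilyloxy)but-2-enoyl]-1,3-oxazolidin-2-one | CC(C)(C)[Si](C)(C)OC/C=C/C(=O)N1[C@@H](Cc2ccccc2)COC1=O | intermediate
19 | {1-[(1R,3aS,7aR)-4,4,7a-trimethyloctahydro-1H-inden-1-yl]ethenyl}lithium | [Li]C(=C)[C@H]1CC[C@H]2C(C)(C)CCC[C@]12C | intermediate (not isolated)
20 | {1-[(1S,3aS,7aS)-4,4,7a-trimethyloctahydro-1H-inden-1-yl]ethenyl}copper | [Cu]C(=C)[C@H]1CC[C@H]2C(C)(C)CCC[C@]12C | intermediate (not isolated)
21 | (4S)-4-benzyl-3-{(3R)-3-[(tert-butyldimethylsilyloxy)methyl]-4-[(1R,3aS,7aS)-4,4,7a-trimethyloctahydro-1H-inden-1-yl]pent-4-enoyl}-1,3-oxazolidin-2-one | C=C([C@H]1CC[C@H]2C(C)(C)CCC[C@]12C)[C@H](CO[Si](C)(C)C(C)(C)C)CC(=O)N1[C@@H](Cc2ccccc2)COC1=O | intermediate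
22 | ethyl glyoxylate | CCOC(=O)C=O | starting material
23 | (Z)-dibutylboron enolate of 21 | C=C([C@H]1CC[C@H]2C(C)(C)CCC[C@]12C)[C@H](CO[Si](C)(C)C(C)(C)C)/C=C(\OB(CCCC)CCCC)N1[C@@H](Cc2ccccc2)COC1=O | intermediate (not isolated)
24 | ethyl (2S,3S,4R)-3-{[(4S)-4-benzyl-2-oxo-1,3-oxazolidin-3-yl]carbonyl}-4-[(tert-butyldimethylsilyloxy)methyl]-2-hydroxy-5-[(1R,3aS,7aS)-4,4,7a-trimethyloctahydro-1H-inden-1-yl]hex-5-enoate | C=C([C@H]1CC[C@H]2C(C)(C)CCC[C@]12C)[C@H](CO[Si](C)(C)C(C)(C)C)[C@@H]([C@H](O)C(=O)OCC)C(=O)N1[C@@H](Cc2ccccc2)COC1=O | intermediate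
25 | ethyl (2S,3R,4R)-4-[(tert-butyldimethylsilyloxy)methyl]-2-hydroxy-3-(hydroxymethyl)-5-[(1R,3aS,7aS)-4,4,7a-trimethyloctahydro-1H-inden-1-yl]hex-5-enoate | C=C([C@H]1CC[C@H]2C(C)(C)CCC[C@]12C)[C@H](CO[Si](C)(C)C(C)(C)C)[C@H](CO)[C@H](O)C(=O)OCC | intermediate (not isolated)
26 | (3S,4R)-3-hydroxy-4-{(2R)-1-hydroxy-3-[(1R,3aS,7aS)-4,4,7a-trimethyloctahydro-1H-inden-1-yl]but-3-en-2-yl}oxolan-2-one | C=C([C@H]1CC[C@H]2C(C)(C)CCC[C@]12C)[C@H](CO)[C@@H]1COC(=O)[C@H]1O | intermediate
27 | (2R)-2-[(3R,4S)-4-hydroxy-5-oxooxolan-3-yl]-3-[(1R,3aS,7aS)-4,4,7a-trimethyloctahydro-1H-inden-1-yl]but-3-en-1-yl acetate | C=C([C@H]1CC[C@H]2C(C)(C)CCC[C@]12C)[C@H](COC(C)=O)[C@@H]1COC(=O)[C@H]1O | target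

Total step count: 13. Longest linear sequence: 11 steps (steps 1–7 and 10–13); steps 8 and 9 make the enoyl imide 18 on a side branch.

Steps most likely to fail

Step 3. The cascade may stall at open-chain trienes formed by proton loss from the pentadienyl cation, acid may ionise the silyloxy group that becomes dienylic once 8 has formed, and the sense or degree of conrotation may be poor. The fallback sets out from 4 and comes back to the route at 8. Iodide 4 is lithiated (t-BuLi) and silylated (Me3SiCl) to the (E)-vinylsilane F1. Commercial 2,6,6-trimethylcyclohex-1-ene-1-carboxylic acid is converted with oxalyl chloride into the acid chloride F2. SnCl4-mediated ipso-acylation of F1 by F2 and Nazarov cyclisation of the resulting divinyl ketone in the same flask (vinylsilane cyclopentenone annulation) still form both ring bonds in one operation, now through an oxygen-stabilised cation, and give the cyclopentenone F3. Luche reduction (NaBH4, CeCl3·7H2O) gives the allylic alcohol F4, and dehydration with the Burgess reagent gives 8.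

Step 4. Hydrogen may reach the hindered C3=C3a alkene, flanked by two quaternary carbons, from the wrong face or not at all, giving cis-fused or partly reduced material. The fallback sets out from 8 and comes back at 9. Brief hydrogenation at 1 atm over Rh/Al2O3 reduces only the accessible C1=C2 alkene and gives the mono-alkene F5. Hydrogen-atom-transfer hydrogenation (Mn(dpm)3, PhSiH3, t-BuOOH, i-PrOH) then reduces the remaining alkene through the tertiary C3a radical, which should take up hydrogen anti to the angular methyl to give the trans-fused 9.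

Step 10. The alkenyllithium may be protonated before transmetalation, the hindered α-branched alkenyl group may transfer slowly from copper, and facial selectivity may erode if the chelated s-cis imide is not the reacting conformer. The fallback sets out from 11 and comes back at 21. Kinetic enolisation and triflation (KHMDS, PhNTf2) give the alkenyl triflate F6, and Miyaura borylation (B2pin2, PdCl2(dppf), KOAc, dioxane) gives the alkenyl boronate F7. Rhodium-catalysed conjugate addition of F7 to 18 ([Rh(OH)(cod)]2, a chiral bisphosphine matched to the auxiliary, dioxane/H2O) then gives 21.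

Further compounds

F1 | step 3 | (S,E)-trimethyl[3-(triisopropylsilyloxy)but-1-en-1-yl]silane | C[C@H](O[Si](C(C)C)(C(C)C)C(C)C)/C=C/[Si](C)(C)C
F2 | step 3 | 2,6,6-trimethylcyclohex-1-ene-1-carbonyl chloride | CC1=C(C(=O)Cl)C(C)(C)CCC1
F3 | step 3 | (3aS)-3a,7,7-trimethyl-3-[(1S)-1-(triisopropylsilyloxy)ethyl]-3a,4,5,6,7,7a-hexahydro-1H-inden-1-one (C7a epimerisable) | C[C@H](O[Si](C(C)C)(C(C)C)C(C)C)C1=CC(=O)C2C(C)(C)CCC[C@]12C
F4 | step 3 | (3aS)-3a,7,7-trimethyl-3-[(1S)-1-(triisopropylsilyloxy)ethyl]-3a,4,5,6,7,7a-hexahydro-1H-inden-1-ol (epimer mixture at C1 and C7a) | C[C@H](O[Si](C(C)C)(C(C)C)C(C)C)C1=CC(O)C2C(C)(C)CCC[C@]12C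
F5 | step 4 | {(1S)-1-[(1S,7aR)-4,4,7a-trimethyl-2,4,5,6,7,7a-hexahydro-1H-inden-1-yl]ethoxy}tri(propan-2-yl)silane | C[C@H](O[Si](C(C)C)(C(C)C)C(C)C)[C@H]1CC=C2C(C)(C)CCC[C@]12C
F6 | step 10 | 1-[(1S,3aS,7aS)-4,4,7a-trimethyloctahydro-1H-inden-1-yl]ethenyl trifluoromethanesulfonate | C=C(OS(=O)(=O)C(F)(F)F)[C@H]1CC[C@H]2C(C)(C)CCC[C@]12C
F7 | step 10 | 4,4,5,5-tetramethyl-2-{1-[(1R,3aS,7aR)-4,4,7a-trimethyloctahydro-1H-inden-1-yl]ethenyl}-1,3,2-dioxaborolane | C=C(B1OC(C)(C)C(C)(C)O1)[C@H]1CC[C@H]2C(C)(C)CCC[C@]12C
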